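(All runs come from a simulation on assumed constants, noise included.)

- The question is how much target the flask holds at 40 min and which late move adds most to it, given two runs that slow down with substrate still in them.

all flasks: substrate 0.050 M; free catalyst 0.25 mM; impurity 0.34 mM

| run | partner | temperature | remark | time |
|---|---|---|---|---|
| midnight | 0.10 M | 90 °C | the very flask that is asked about, followed so far |  |
| autumn | 0.10 M | 75 °C | run made earlier |  |
| flask | 0.100 M | 90 °C |  | 40 min |

| run | time / min | target / % | substrate / % |
|---|---|---|---|
| midnight | 2.50 | 18.1 | 75.3 |
| midnight | 6.00 | 27.5 | 62.8 |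
| midnight | 15.0 | 34.9 | 54.3 |
| midnight | 30.0 | 37.2 | 52.5 |
| autumn | 5.00 | 11.2 | 82.8 |
| autumn | 12.0 | 18.5 | 72.9 |
| autumn | 30.0 | 25.2 | 63.9 |
| autumn | 60.0 | 27.7 | 60.5 |

(each reading ± 0.3 percentage points)

- maple: at 40 min take out 90% of the by-product then present, then wait 40 min
- birch: at 40 min raise the temperature by 10 K, then wait 40 min
- cedar: change nothing and wait 40 min more
- oak: at 40 min add free catalyst, 100% of the amount charged, then wait 40 min
- larch: at 40 min add partner, 50.0% of the amount charged, then wait 40 min

- target, in percent of the substrate first charged, at 40 min
- which option adds most target ("none" when 2 percentage points or less is all one gets) (maple / birch / cedar / oak / larch / none)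
- target present, in percent of the substrate first charged, after birch
- target present, in percent of the substrate first charged, after oak

- what is added takes up no volume worth counting
- a reading or a percentage of target counts all its forms, free or not
- a reading of substrate is of its free form alone

- Two extreme versions of the midnight flask can be solved in the head: with a catalyst that lasts, target climbs until the substrate charge is used up, and with a catalyst taken by the impurity before its first turn, target stays at zero.
- The midnight flask lies between them, since its last reading stands at 37.2% target with 52.5% substrate, after a gain of 2.3 percentage points over its last interval, and the last autumn reading likewise stands at 27.7% with 60.5% substrate.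
- Equal charges of catalyst and impurity are the zero of the scale; this flask charges 0.34 mM against 0.25 mM, which gives 26.5% as the impurity surplus, the share of the impurity charge left over once each catalyst has taken one impurity.
- Taking the loss as one to one, the free catalyst in this flask is the limiting reagent of that loss, because its charge is smaller than the impurity charge, so the reckoning here puts target at 40 min close to the last midnight reading.
- By the same reckoning, oak is the option that changes the sign of the surplus, because the catalyst charged and added together is more than the impurity charge, so the leftover impurity takes 36.0% of the added catalyst and leaves the rest working.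
- The forecast gives 37.6% (37.1% to 38.3%), names oak, and puts birch at 37.9% and oak at 85% (68% to 96%), on this ground: “Waiting, heating, adding partner or removing by-product therefore give almost nothing”.
- The flask gives 36.9% at 40 min and 37.0% after birch, and oak comes out best, adding 62 points to reach 99.3%, which is above the forecast's high end of 96%.

    free catalyst + impurity → spent catalyst (k = 6600 M⁻¹ min⁻¹, Ea = 60.0 kJ mol⁻¹)
    substrate + catalyst intermediate B → catalyst intermediate C (k = 6100 M⁻¹ min⁻¹, Ea = 50.0 kJ mol⁻¹)
    free catalyst + target ⇌ idle complex, settled at all times (K = 46.0 M⁻¹, ΔH = −24.0 kJ mol⁻¹)
    partner + free catalyst ⇌ catalyst intermediate A (K = 29.0 M⁻¹, k = 3900 M⁻¹ min⁻¹, Ea = 63.0 kJ mol⁻¹, ΔH = −13.0 kJ mol⁻¹)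
    substrate + target ⇌ idle adduct, settled at all times (K = 17.0 M⁻¹, ΔH = −22.0 kJ mol⁻¹)
    catalyst intermediate A ⇌ by-product + catalyst intermediate B (K = 0.0450 M, k = 50.0 min⁻¹, Ea = 101 kJ mol⁻¹, ΔH = −32.0 kJ mol⁻¹)
    catalyst intermediate C → free catalyst + target (k = 140 min⁻¹, Ea = 78.0 kJ mol⁻¹)
    (constants at 90 °C)

- Left alone, the flask has come to rest: at ten times the time target stands at 37.0%, free catalyst goes from 0.0269% to 0% of its charge, and impurity goes from 27% to 26.5% of its charge, against a surplus of 26.5%. A neighbour flask, charged with 1.5 × 10⁻⁴ M of free catalyst, has a surplus of 55.9% by the same rule, and at 40 min it holds 56% of its impurity.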